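**Runs so far.** Saturday's run is my starting point, with the two others beside it.

| flask | solid substrate | coupling partner | temperature | remark | time |
|---|---|---|---|---|---|
| Saturday's | 20 mM | 1.7 equiv (in portions, 4) | 95 °C | run made earlier; portions every 1.5 min |  |
| Tuesday's | 20 mM | 2.6 equiv (in portions, 4) | 106 °C | run made earlier; portions every 1.5 min |  |
| Sunday's | 30 mM | 1.2 equiv (in portions, 4) | 95 °C | run made earlier; portions every 1.5 min |  |
| south-west | 20 mM | 1.20 equiv | 110 °C | everything together at the start | 6.0 min |
| north-west | 20 mM | 1.20 equiv (in portions, 4) | 90 °C | the portions of coupling partner follow each other after 1.5 min, the first at the start | 6.0 min |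

| run | time / min | target / % | side product / % | solid substrate / % |
|---|---|---|---|---|
| Saturday's | 0.833 | 3.2 | 2.1 | 58.1 |
| Saturday's | 2.00 | 11.8 | 10.4 | 29.3 |
| Saturday's | 4.00 | 35.7 | 26.9 | 0 |
| Saturday's | 6.00 | 52.9 | 34.7 | 0 |
| Tuesday's | 0.250 | 0.9 | 0.8 | 83.6 |
| Tuesday's | 0.417 | 3.5 | 0 | 74.6 |
| Tuesday's | 1.00 | 8.2 | 5.3 | 50.6 |
| Tuesday's | 2.50 | 33.8 | 23.2 | 3.3 |
| Sunday's | 1.50 | 3.9 | 3.3 | 59.4 |
| Sunday's | 3.00 | 15.2 | 12.5 | 37.7 |
| Sunday's | 5.00 | 38.4 | 23.8 | 7.0 |
| Sunday's | 6.00 | 48.0 | 28.8 | 0 |

(each reading ± 0.5 percentage points)

- a species is counted by the solid substrate in it: one side product counts as two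
- at the start none of the solid substrate is in solution
- what has only dissolved of solid substrate counts as not reacted
- a reading or a percentage of target counts all its forms, free or not

- which of the two ends with the higher share of target in all that became target or side product ("neither" if they lie within 2 percentage points) (south-west / north-west / neither)
- share of target in all that became target or side product, south-west
- share of target in all that became target or side product, north-west

**Partner odds.** In Saturday's run, from 4.00 min to 6.00 min, target gains 17 percentage points and side product 7.8 points. That is 2.21 of target per side product. Taking partner as charged minus target, [coupling partner] averages 20.9 mM there. I call the gain ratio divided by [coupling partner] the partner odds, a selectivity factor per mM: 0.106 /mM. Tuesday's hotter run gives 0.0935 /mM, so I carry Saturday's value to both new flasks. The share is then odds over one plus odds.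

**The bracket.** South-west starts at 24.0 mM of coupling partner. Held there, the odds give 71.7%, my upper bound. Taking that share as target leaves 9.66 mM. Held there, the odds give 50.5%, my lower bound. The mean of both levels, 16.8 mM, gives 64.0%, my number for south-west. North-west's portions reach the same 24.0 mM of coupling partner, so its upper bound is the same 71.7%. Until the last portion, at 4.50 min, north-west has at most 18.0 mM charged, less than south-west. At equal target made it then holds less coupling partner, so on the same odds I expect a lower share in north-west than in south-west. I pick south-west.

**The forecast.** It says south-west, with 60% for south-west and 56% for north-west, on the ground that “Target rate per dissolved substrate rises with free partner”. Its south-west value stands inside my bracket, lower than my number.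

**The flask.** South-west ends at 58.5% and north-west at 53.7%, so south-west leads by 4.8 points. The forecast held on all three counts.

    solid substrate ⇌ dissolved substrate, rate k1*(cs1 - [dissolved substrate]) while solid is left; crystals form when [dissolved substrate] > cs1 (solubility = 14.0 mM, k = 0.0176 /s)
    dissolved substrate + coupling partner → target (k = 0.313 /M/s, Ea = 48.0 kJ/mol)
    dissolved substrate + target → side product (k = 1.46 /M/s, Ea = 54.0 kJ/mol)
    solid product ⇌ target, rate k4*(cs4 - [target]) while solid is left; crystals form when [target] > cs4 (solubility = 0.720 mM, k = 0.764 /s)
    (constants at 90 °C)

**A neighbour.** South-west's 58.5% lies inside my bracket, lower than my 64.0%. The neighbour is south-west with 2.00 equiv of coupling partner, so it starts at 40.0 mM. In that neighbour flask the odds give an upper bound of 80.9%, which leaves 23.8 mM. The mean level, 31.9 mM, gives 77.2% for the neighbour. The neighbour flask gives 75.8%.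

(The earlier runs and the new flask were generated by integration with constants of no real substance, noise included.)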